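**Plan**

- Retrosynthesis: ring A (C4a, C5–C8, C8a) is a phloroglucinol in which C6–C7–C8, with the prenyl group on C6, is the carbon chain of 6-methylhept-5-en-2-one. Cutting C8–C8a and C5–C6 therefore leaves that ketone and a 4-pyranone that already is ring C, carrying ring B on C2, the side chain on C3, an ester carbon as the future C5 and a methylthio leaving group on the future C8a.
- The pyranone is cut at O1–C8a and C4a–C8a (carbon from CS2), at C2–C3 (aroylation of a β-keto ester dianion) and at C3–C1'' (acetoacetate dianion plus a terminal epoxide; C1''–C8'' denote the side chain).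
- Forward: geraniol gives the side-chain epoxide; methyl acetoacetate is joined to it and then aroylated; CS2/MeI closes ring C; the ketone enolate builds ring A; acid unmasks the target.
- Stereochemistry: both centres come from the Katsuki–Sharpless epoxidation of geraniol with L-(+)-diethyl tartrate, which gives the (2S,3S)-epoxide. Anti hydration inverts the tertiary carbon to (3''R) while C2'' keeps its oxygen (2''S); no later step breaks a bond at either centre.

Key step: step 10

Remark: read from the SMILES, the target side chain is (2S) at CH(OH) and (3R) at C(CH3)(OH). C4 of 11 and 12 lies between two ketones, is enolised and is drawn without a descriptor; it becomes sp2 in 13.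

**Step 1**
Reactants: 1 geraniol
Product: 2 [(2S,3S)-3-methyl-3-(4-methylpent-3-en-1-yl)oxiran-2-yl]methanol
Conditions: Ti(OiPr)4 (5 mol %), L-(+)-diethyl tartrate (7.5 mol %), t-BuOOH (2 equiv), 4 Å molecular sieves, CH2Cl2, −20 °C
Reagents that add atoms: tert-butyl hydroperoxide, CC(C)(C)OO
Why: Katsuki–Sharpless asymmetric epoxidation is directed by the allylic hydroxyl to the C2–C3 alkene only, and the L-(+)-tartrate ligand should deliver oxygen to the face that gives the (2S,3S)-epoxide.

**Step 2**
Reactants: 2 [(2S,3S)-3-methyl-3-(4-methylpent-3-en-1-yl)oxiran-2-yl]methanol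
Product: 3 [(2S,3S)-3-methyl-3-(4-methylpent-3-en-1-yl)oxiran-2-yl]methyl 4-methylbenzenesulfonate
Conditions: TsCl (1.2 equiv), Et3N (1.5 equiv), DMAP (5 mol %), CH2Cl2, 0 °C
Reagents that add atoms: 4-toluenesulfonyl chloride, Cc1ccc(cc1)S(Cl)(=O)=O
Why: Sulfonylation of the primary alcohol under amine base leaves the epoxide intact, installs the leaving group for step 4 and further deactivates C2 towards opening.

**Step 3**
Reactants: 3 [(2S,3S)-3-methyl-3-(4-methylpent-3-en-1-yl)oxiran-2-yl]methyl 4-methylbenzenesulfonate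
Product: 4 (2S,3R)-2,3-dihydroxy-3,7-dimethyloct-6-en-1-yl 4-methylbenzenesulfonate
Conditions: HClO4 (5 mol %), THF/H2O (3:1), 0 °C to rt
Reagents that add atoms: water, O
Why: Acid-catalysed epoxide hydration, in which water should attack the protonated oxirane at the tertiary carbon from the side opposite to the leaving oxygen (borderline SN2), inverting C3 to R while C2 keeps its oxygen and its S configuration.

**Step 4**
Reactants: 4 (2S,3R)-2,3-dihydroxy-3,7-dimethyloct-6-en-1-yl 4-methylbenzenesulfonate
Product: 5 (2R)-6-methyl-2-[(2S)-oxiran-2-yl]hept-5-en-2-ol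
Conditions: K2CO3 (1.5 equiv), MeOH, 0 °C
Reagents that add atoms: none
Why: Intramolecular Williamson etherification (3-exo-tet) of the secondary alkoxide onto the primary sulfonate closes the terminal epoxide without touching either stereocentre, and the weak base at low temperature should keep the tertiary hydroxyl from starting a Payne rearrangement.

**Step 5**
Reactants: 5 (2R)-6-methyl-2-[(2S)-oxiran-2-yl]hept-5-en-2-ol; 6 methyl acetoacetate
Product: 7 methyl (6S,7R)-6,7-dihydroxy-7,11-dimethyl-3-oxododec-10-enoate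
Conditions: 6 (3 equiv), NaH then n-BuLi (3 equiv each), THF, 0 °C; 5, then BF3·OEt2 (1.5 equiv), −78 °C; aq NH4Cl
Reagents that add atoms: none
Why: γ-Alkylation of a β-keto ester dianion by a terminal epoxide under BF3·OEt2 activation should occur at the unsubstituted CH2 (the first equivalent of dianion only removes the tertiary OH proton), and neither stereocentre is involved.

**Step 6**
Reactants: 7 methyl (6S,7R)-6,7-dihydroxy-7,11-dimethyl-3-oxododec-10-enoate
Product: 8 methyl 3-oxo-5-[(4S,5R)-2,2,5-trimethyl-5-(4-methylpent-3-en-1-yl)-1,3-dioxolan-4-yl]pentanoate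
Conditions: 2-methoxypropene (3 equiv), pyridinium p-toluenesulfonate (5 mol %), CH2Cl2, 0 °C; then Et3N
Reagents that add atoms: 2-methoxypropene, COC(C)=C
Why: Kinetic isopropylidenation of the vicinal secondary/tertiary diol with an enol ether under mild acid should outrun hemiketalisation–dehydration of the γ-hydroxy ketone, and the C–O bonds at both stereocentres stay intact.

**Step 7**
Reactants: 9 methyl 2,4-dihydroxybenzoate
Product: 10 methyl 2,4-bis(methoxymethoxy)benzoate
Conditions: NaH (2.5 equiv), MOMCl (2.5 equiv), DMF, 0 °C to rt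
Reagents that add atoms: chloromethyl methyl ether, COCCl
Why: Williamson etherification through the sodium phenoxides protects both phenols, including the hydrogen-bonded ortho hydroxyl.

**Step 8**
Reactants: 8 methyl 3-oxo-5-[(4S,5R)-2,2,5-trimethyl-5-(4-methylpent-3-en-1-yl)-1,3-dioxolan-4-yl]pentanoate; 10 methyl 2,4-bis(methoxymethoxy)benzoate
Product: 11 methyl 5-[2,4-bis(methoxymethoxy)phenyl]-3,5-dioxo-4-{[(4S,5R)-2,2,5-trimethyl-5-(4-methylpent-3-en-1-yl)-1,3-dioxolan-4-yl]methyl}pentanoate
Conditions: 8, LiN(iPr)2 (3.2 equiv), THF, −78 to 0 °C; 10 (1.3 equiv), 0 °C to rt; aq NH4Cl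
Reagents that add atoms: none
Why: Claisen-type γ-acylation of a β-keto ester dianion by an aryl ester, in which the dianion of 8 reacts at its more basic γ-carbon and the third equivalent of base holds the more acidic tricarbonyl product as its salt; the new C4 centre is enolised and has no stereochemical consequence.

**Step 9**
Reactants: 11 methyl 5-[2,4-bis(methoxymethoxy)phenyl]-3,5-dioxo-4-{[(4S,5R)-2,2,5-trimethyl-5-(4-methylpent-3-en-1-yl)-1,3-dioxolan-4-yl]methyl}pentanoate
Product: 13 methyl 6-[2,4-bis(methoxymethoxy)phenyl]-2-(methylsulfanyl)-4-oxo-5-{[(4S,5R)-2,2,5-trimethyl-5-(4-methylpent-3-en-1-yl)-1,3-dioxolan-4-yl]methyl}-4H-pyran-3-carboxylate, via ketene dithioacetal 12 (not isolated)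
Conditions: K2CO3 (3 equiv), CS2 (1.2 equiv), DMF, 0 °C to rt; MeI (2.1 equiv), 0 °C to rt; then 50 °C
Reagents that add atoms: carbon disulfide, S=C=S; iodomethane, CI
Why: Dithiocarboxylation of the C2 methylene between ketone and ester and double S-methylation (standard α-oxo ketene dithioacetal synthesis) give 12, whose enolised aryl ketone oxygen should add to the bis(methylsulfanyl) carbon and expel methanethiolate (6-endo-trig addition–elimination, as in 2-(methylsulfanyl)chromone syntheses), while the hindered C4 methine should not compete for CS2.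

**Step 10**
Reactants: 13 methyl 6-[2,4-bis(methoxymethoxy)phenyl]-2-(methylsulfanyl)-4-oxo-5-{[(4S,5R)-2,2,5-trimethyl-5-(4-methylpent-3-en-1-yl)-1,3-dioxolan-4-yl]methyl}-4H-pyran-3-carboxylate; 14 6-methylhept-5-en-2-one
Product: 16 2-[2,4-bis(methoxymethoxy)phenyl]-5,7-dihydroxy-6-(3-methylbut-2-en-1-yl)-3-{[(4S,5R)-2,2,5-trimethyl-5-(4-methylpent-3-en-1-yl)-1,3-dioxolan-4-yl]methyl}-4H-chromen-4-one, via acylmethyl pyranone 15 (not isolated)
Conditions: LiN(iPr)2 (1.3 equiv), 14 (1.3 equiv, added to the base), THF, −78 °C; 13, −78 to −40 °C; LiN(iPr)2 (2.5 equiv), −78 to 0 °C; aq NH4Cl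
Reagents that add atoms: none
Why: Proposed new method: the kinetic lithium enolate of 14 (methyl side) should add to C2 of pyranone 13, a vinylogous thioester carbon activated by both the C4 ketone and the C3 ester, and expel methanethiolate to give 15, which creates the C8–C8a bond of the flavone. Further base then removes the doubly activated CH2 proton and a proton from the other α-carbon of the side-chain ketone, and the terminal carbanion of this dianion attacks the C3 ester in a 6-(enolexo)-exo-trig Claisen condensation (C5–C6 bond), after which loss of methoxide and two enolisations aromatise ring A to the 5,7-diol with prenyl on C6. The closest known reaction types are the [3+3] aromatic annulation of α-oxo ketene dithioacetals with ketone enolates and the Claisen cyclisation of polycarbonyl dianions to acylphloroglucinols. No stereocentre is formed, and the two acetonide stereocentres are not enolisable and lie outside the reacting system. The step needs enolisation of 14 at CH3 rather than CH2, which the hindered amide base at −78 °C with inverse addition should secure, and attack at C2 rather than at C6 or at the ester carbonyl, which the thiolate leaving group, the double activation and the shielding of C6 by the ortho-substituted aryl group and the neighbouring side chain should secure. Ring opening at O1–C2 instead of thiolate loss would be harmless, because the opened enolate can reclose on the same carbon with loss of thiolate.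

**Step 11**
Reactants: 16 2-[2,4-bis(methoxymethoxy)phenyl]-5,7-dihydroxy-6-(3-methylbut-2-en-1-yl)-3-{[(4S,5R)-2,2,5-trimethyl-5-(4-methylpent-3-en-1-yl)-1,3-dioxolan-4-yl]methyl}-4H-chromen-4-one
Product: 17 2-(2,4-dihydroxyphenyl)-3-[(2S,3R)-2,3-dihydroxy-3,7-dimethyloct-6-en-1-yl]-5,7-dihydroxy-6-(3-methylbut-2-en-1-yl)-4H-chromen-4-one
Conditions: HCl (1.25 M in MeOH), rt to 40 °C
Reagents that add atoms: none
Why: Acid-catalysed acetal exchange with methanol removes both methoxymethyl ethers and the isopropylidene group at their acetal carbons, so no bond to a stereocentre is broken, and the mild acid should spare the two trisubstituted alkenes.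

**Compound list**

1 | geraniol | CC(C)=CCC/C(C)=C/CO | starting material
2 | [(2S,3S)-3-methyl-3-(4-methylpent-3-en-1-yl)oxiran-2-yl]methanol | CC(C)=CCC[C@]1(C)O[C@H]1CO | intermediate
3 | [(2S,3S)-3-methyl-3-(4-methylpent-3-en-1-yl)oxiran-2-yl]methyl 4-methylbenzenesulfonate | CC(C)=CCC[C@]1(C)O[C@H]1COS(=O)(=O)c1ccc(C)cc1 | intermediate
4 | (2S,3R)-2,3-dihydroxy-3,7-dimethyloct-6-en-1-yl 4-methylbenzenesulfonate | CC(C)=CCC[C@@](C)(O)[C@@H](O)COS(=O)(=O)c1ccc(C)cc1 | intermediate
5 | (2R)-6-methyl-2-[(2S)-oxiran-2-yl]hept-5-en-2-ol | CC(C)=CCC[C@@](C)(O)[C@@H]1CO1 | intermediate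
6 | methyl acetoacetate | COC(=O)CC(C)=O | starting material
7 | methyl (6S,7R)-6,7-dihydroxy-7,11-dimethyl-3-oxododec-10-enoate | CC(C)=CCC[C@@](C)(O)[C@@H](O)CCC(=O)CC(=O)OC | intermediate
8 | methyl 3-oxo-5-[(4S,5R)-2,2,5-trimethyl-5-(4-methylpent-3-en-1-yl)-1,3-dioxolan-4-yl]pentanoate | CC(C)=CCC[C@@]1(C)OC(C)(C)O[C@H]1CCC(=O)CC(=O)OC | intermediate
9 | methyl 2,4-dihydroxybenzoate | COC(=O)c1ccc(O)cc1O | starting material
10 | methyl 2,4-bis(methoxymethoxy)benzoate | COCOc1ccc(C(=O)OC)c(OCOC)c1 | intermediate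
11 | methyl 5-[2,4-bis(methoxymethoxy)phenyl]-3,5-dioxo-4-{[(4S,5R)-2,2,5-trimethyl-5-(4-methylpent-3-en-1-yl)-1,3-dioxolan-4-yl]methyl}pentanoate | COC(=O)CC(=O)C(C[C@@H]1OC(C)(C)O[C@]1(C)CCC=C(C)C)C(=O)c1ccc(OCOC)cc1OCOC | intermediate
12 | methyl 5-[2,4-bis(methoxymethoxy)phenyl]-2-[bis(methylsulfanyl)methylidene]-3,5-dioxo-4-{[(4S,5R)-2,2,5-trimethyl-5-(4-methylpent-3-en-1-yl)-1,3-dioxolan-4-yl]methyl}pentanoate | COC(=O)C(=C(SC)SC)C(=O)C(C[C@@H]1OC(C)(C)O[C@]1(C)CCC=C(C)C)C(=O)c1ccc(OCOC)cc1OCOC | intermediate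
13 | methyl 6-[2,4-bis(methoxymethoxy)phenyl]-2-(methylsulfanyl)-4-oxo-5-{[(4S,5R)-2,2,5-trimethyl-5-(4-methylpent-3-en-1-yl)-1,3-dioxolan-4-yl]methyl}-4H-pyran-3-carboxylate | COC(=O)c1c(SC)oc(-c2ccc(OCOC)cc2OCOC)c(C[C@@H]2OC(C)(C)O[C@]2(C)CCC=C(C)C)c1=O | intermediate
14 | 6-methylhept-5-en-2-one | CC(=O)CCC=C(C)C | starting material
15 | methyl 6-[2,4-bis(methoxymethoxy)phenyl]-2-(6-methyl-2-oxohept-5-en-1-yl)-4-oxo-5-{[(4S,5R)-2,2,5-trimethyl-5-(4-methylpent-3-en-1-yl)-1,3-dioxolan-4-yl]methyl}-4H-pyran-3-carboxylate | COC(=O)c1c(CC(=O)CCC=C(C)C)oc(-c2ccc(OCOC)cc2OCOC)c(C[C@@H]2OC(C)(C)O[C@]2(C)CCC=C(C)C)c1=O | intermediate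
16 | 2-[2,4-bis(methoxymethoxy)phenyl]-5,7-dihydroxy-6-(3-methylbut-2-en-1-yl)-3-{[(4S,5R)-2,2,5-trimethyl-5-(4-methylpent-3-en-1-yl)-1,3-dioxolan-4-yl]methyl}-4H-chromen-4-one | CC(C)=CCC[C@@]1(C)OC(C)(C)O[C@H]1Cc1c(-c2ccc(OCOC)cc2OCOC)oc2cc(O)c(CC=C(C)C)c(O)c2c1=O | intermediate
17 | 2-(2,4-dihydroxyphenyl)-3-[(2S,3R)-2,3-dihydroxy-3,7-dimethyloct-6-en-1-yl]-5,7-dihydroxy-6-(3-methylbut-2-en-1-yl)-4H-chromen-4-one | CC(C)=CCC[C@@](C)(O)[C@@H](O)Cc1c(-c2ccc(O)cc2O)oc2cc(O)c(CC=C(C)C)c(O)c2c1=O | target

**Step count**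

Total: 11 steps. Longest linear sequence: 10 steps (steps 1–6 and 8–11, from geraniol).

**Steps most likely to fail**

1. Step 10. The enolate may add to the ester carbonyl or to C6 instead of the thiolate-bearing carbon, proton transfer may scramble the enolate regiochemistry before C–C bond formation, or the sequence may stall after the substitution because the second enolisation and Claisen closure do not proceed. The fallback sets out from 13 and returns at 16, using a stabilised carbanion and stepwise known reactions.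
   - The dianion of 6 (NaH, then n-BuLi, THF, 0 °C) is alkylated with 1-bromo-3-methylbut-2-ene to give methyl 7-methyl-3-oxooct-6-enoate F1.
   - Its sodium enolate (NaH, DMF, rt) displaces the methylthio group of 13 by addition–elimination, as active-methylene anions do on methylthio-substituted push–pull alkenes, to give the pyranone β-keto ester F2.
   - LiN(iPr)2 (3 equiv, THF, −78 to 0 °C) forms the γ-dianion of F2, which closes ring A onto the pyranone ester to give the chromene-8-carboxylate F3.
   - Aqueous NaOH in MeOH saponifies the hindered ester to the 8-carboxylic acid F4, a phloroglucinol carboxylic acid that should lose CO2 on acidification and gentle warming to deliver 16.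

2. Step 9. Dithiocarboxylation or C-methylation may occur at the C4 methine between the two ketones, the enol may lactonise onto the ester, or ring closure may take place on the ester carbonyl instead of the dithioacetal carbon. The fallback sets out from 8, returns at 13 and reverses the order of the two events, so that no free tricarbonyl ester is exposed to CS2 and MeI.
   - 8, with its single active methylene, is treated with K2CO3, CS2 and MeI in DMF to give the ketene dithioacetal F5.
   - Ester 10 is saponified (LiOH, THF/H2O) to 2,4-bis(methoxymethoxy)benzoic acid F6 and activated with 1,1'-carbonyldiimidazole as its imidazolide F7.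
   - The lithium enolate of F5 (LiN(SiMe3)2, 2.2 equiv, THF, −78 °C; only the CH2 next to the side chain is enolisable) is C-aroylated by F7 to give 12, which closes to 13 with loss of methanethiolate as in the main route.

3. Step 5. The deprotonated hydroxy epoxide may undergo epoxide migration (Payne rearrangement), the opening may be slow because the dianion and the Lewis acid consume each other, and the γ-hydroxy ketone may cyclise and dehydrate under acid before the diol is protected. The fallback sets out from 5, returns at 8 and uses a nucleophile that leaves no ketone beside the free diol.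
   - LiCH2CN (from MeCN and n-BuLi, 2.2 equiv, THF, −78 to −20 °C) opens the epoxide at its CH2 terminus to give the dihydroxy nitrile F8.
   - 2-Methoxypropene with pyridinium p-toluenesulfonate gives the acetonide nitrile F9.
   - A Blaise reaction (activated Zn, methyl bromoacetate, THF, reflux) gives the enamino ester F10, and brief hydrolysis with cold dilute aqueous HCl gives 8.

**Further compounds**

F1 | step 10 | methyl 7-methyl-3-oxooct-6-enoate | COC(=O)CC(=O)CCC=C(C)C
F2 | step 10 | methyl 6-[2,4-bis(methoxymethoxy)phenyl]-2-(1-methoxy-7-methyl-1,3-dioxooct-6-en-2-yl)-4-oxo-5-{[(4S,5R)-2,2,5-trimethyl-5-(4-methylpent-3-en-1-yl)-1,3-dioxolan-4-yl]methyl}-4H-pyran-3-carboxylate | COC(=O)c1c(C(C(=O)OC)C(=O)CCC=C(C)C)oc(-c2ccc(OCOC)cc2OCOC)c(C[C@@H]2OC(C)(C)O[C@]2(C)CCC=C(C)C)c1=O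
F3 | step 10 | methyl 2-[2,4-bis(methoxymethoxy)phenyl]-5,7-dihydroxy-6-(3-methylbut-2-en-1-yl)-4-oxo-3-{[(4S,5R)-2,2,5-trimethyl-5-(4-methylpent-3-en-1-yl)-1,3-dioxolan-4-yl]methyl}-4H-chromene-8-carboxylate | CC(C)=CCC[C@@]1(C)OC(C)(C)O[C@H]1Cc1c(-c2ccc(OCOC)cc2OCOC)oc2c(C(=O)OC)c(O)c(CC=C(C)C)c(O)c2c1=O
F4 | step 10 | 2-[2,4-bis(methoxymethoxy)phenyl]-5,7-dihydroxy-6-(3-methylbut-2-en-1-yl)-4-oxo-3-{[(4S,5R)-2,2,5-trimethyl-5-(4-methylpent-3-en-1-yl)-1,3-dioxolan-4-yl]methyl}-4H-chromene-8-carboxylic acid | CC(C)=CCC[C@@]1(C)OC(C)(C)O[C@H]1Cc1c(-c2ccc(OCOC)cc2OCOC)oc2c(C(=O)O)c(O)c(CC=C(C)C)c(O)c2c1=O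
F5 | step 9 | methyl 2-[bis(methylsulfanyl)methylidene]-3-oxo-5-[(4S,5R)-2,2,5-trimethyl-5-(4-methylpent-3-en-1-yl)-1,3-dioxolan-4-yl]pentanoate | COC(=O)C(=C(SC)SC)C(=O)CC[C@@H]1OC(C)(C)O[C@]1(C)CCC=C(C)C
F6 | step 9 | 2,4-bis(methoxymethoxy)benzoic acid | COCOc1ccc(C(=O)O)c(OCOC)c1
F7 | step 9 | [2,4-bis(methoxymethoxy)phenyl](1H-imidazol-1-yl)methanone | COCOc1ccc(C(=O)n2ccnc2)c(OCOC)c1
F8 | step 5 | (4S,5R)-4,5-dihydroxy-5,9-dimethyldec-8-enenitrile | CC(C)=CCC[C@@](C)(O)[C@@H](O)CCC#N
F9 | step 5 | 3-[(4S,5R)-2,2,5-trimethyl-5-(4-methylpent-3-en-1-yl)-1,3-dioxolan-4-yl]propanenitrile | CC(C)=CCC[C@@]1(C)OC(C)(C)O[C@H]1CCC#N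
F10 | step 5 | methyl (2Z)-3-amino-5-[(4S,5R)-2,2,5-trimethyl-5-(4-methylpent-3-en-1-yl)-1,3-dioxolan-4-yl]pent-2-enoate | COC(=O)/C=C(\N)CC[C@@H]1OC(C)(C)O[C@]1(C)CCC=C(C)C
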